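In a one-step world, where each hand of substrate meets reagent by its own step and nothing passes between the hands, one number stays constant however far the reagent falls: the logarithm of the fraction of its own charge left of the left-handed substrate, over the same logarithm for the right-handed substrate. That constant is the selectivity factor. We call the number, wherever it is read, the hand ratio.

| flask | left-handed substrate | right-handed substrate | reagent | racemization catalyst | added ligand | remark | time |
|---|---|---|---|---|---|---|---|
| gamma | 0.54 M | 0.54 M | 1.76 M | 96 mM | 98 mM | run made earlier |  |
| theta | 1.2 M | 1.2 M | 1.76 M | 96 mM | 98 mM | run made earlier |  |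
| alpha | 0.80 M | 0.80 M | 1.76 M | 140 mM | 98 mM | run made earlier |  |
| flask | 0.80 M | 0.80 M | 1.76 M | 96 mM | 98 mM |  | 4.0 d |

- gamma (time / d: left-handed substrate / %, right-handed substrate / %): 0.417: 32.0, 42.7; 0.625: 26.6, 41.0; 1.04: 19.6, 35.4; 1.67: 13.9, 28.2; 3.00: 7.3, 19.5; 5.00: 3.8, 12.3
- theta (time / d: left-handed substrate / %, right-handed substrate / %): 0.333: 34.9, 44.7; 0.833: 26.4, 38.1; 1.67: 19.4, 32.6; 2.50: 15.8, 28.7; 4.00: 13.6, 23.8; 5.00: 13.6, 21.9
- alpha (time / d: left-handed substrate / %, right-handed substrate / %): 0.417: 32.8, 43.1; 0.833: 24.4, 37.8; 1.25: 19.2, 32.4; 2.50: 12.4, 23.5; 5.00: 6.0, 15.1

(standard deviation of a reading: 0.5 percentage points)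

1. part of the left-handed substrate and right-handed substrate charged together that has reacted at 4.0 d
2. excess of left-handed product over right-handed product in the product at 4.0 d
3. excess of right-handed substrate over left-handed substrate among what is left of the two at 4.0 d

- reagent is single-handed; left-handed substrate and right-handed substrate are mirror images of each other, charged as a racemate, each of them at the stated concentration
- what was read earlier has a scatter of 0.5 percentage points, one standard deviation
- steps that have been proposed: reagent + right-handed substrate -> right-handed product; 2 racemization catalyst -> spent catalyst; left-handed substrate + racemization catalyst <-> right-handed substrate + racemization catalyst; racemization catalyst + added ligand <-> idle complex; reagent + left-handed substrate -> left-handed product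
- an excess is below zero if the other one leads
- the handed part of reagent does not stay in what it makes, so the products of the two hands are mirror images too

We climb by time. At the first gamma reading the left-handed substrate shows an apparent half-life of 0.648 d and the right-handed substrate a longer one of 1.83 d, so the hand ratio reads 2.82 there. The asked 4.0 d is longer than both, so for the flask we look at the late readings too. The hand ratio drifts: gamma reads 2.04 at 3.00 d and 1.84 at 5.00 d, and theta reads 1.75 at 4.00 d. That drift is the direction of the proposed racemization, which feeds the left-handed substrate from the right-handed one once the right leads.

The flask's charge of 0.80 M lies near the geometric mean of gamma and theta, so we take the middle of their values as our estimate of the late hand ratio for the flask, 1.85. The same middle gives 19.2% of right-handed substrate, and the ratio then gives 8.53% of left-handed. Our reckoning is therefore 72.3% reacted and a substrate excess of 38.5%. The readings show no product, so we leave the product excess open.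

The forecast differs from our reckoning, with 73.2% reacted and a substrate excess of 36%, and it adds a product excess of 39%, holding that the “left-handed substrate reacts about four times faster”.

The flask gives 73.9% reacted, a product excess of 44.0% and a substrate excess of 40.8%.

    reagent + right-handed substrate → right-handed product (k = 1.20 × 10⁻⁴ M⁻¹ min⁻¹)
    2 racemization catalyst → spent catalyst (k = 0.00450 M⁻¹ min⁻¹)
    left-handed substrate + racemization catalyst ⇌ right-handed substrate + racemization catalyst, rate k3*[racemization catalyst]*[left-handed substrate] forward; the back reaction follows from the equilibrium constant (k = 0.00470 M⁻¹ min⁻¹)
    racemization catalyst + added ligand ⇌ idle complex (K = 5.80 M⁻¹, k = 0.630 M⁻¹ min⁻¹)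
    reagent + left-handed substrate → left-handed product (k = 4.90 × 10⁻⁴ M⁻¹ min⁻¹)

At 4.00 d the flask holds 7.71% of left-handed and 18.4% of right-handed substrate, a hand ratio of 1.87 against our 1.85. The neighbour flask charged with 0.038 M of racemization catalyst holds 6.62% and 20.6% at the same time, so its hand ratio is higher, 2.28, while the selectivity factor of the two reagent steps is 4.08.

All runs were generated by integration for an exercise; noise was put on by code.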